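## The problem

Target 24 is a trans-2-aryl-3-methyl-2,3-dihydro-1,4-benzodioxine. A dioxane ring (O1, C2, C3, O4) is fused through C4a and C8a to a benzene ring (ring A) that carries a methoxy group at C5 and an (E)-prop-1-enyl group at C7. A 4-hydroxy-3,5-dimethoxyphenyl group (ring B) sits on C2.

The two oxygens must be joined to the unsymmetrical ring A in the right sense. O4, bonded to the methyl-bearing C3, belongs on C4a next to the C5 methoxy group. O1, bonded to the benzylic C2, belongs on C8a.

C2 and C3 are adjacent, both R, with aryl and methyl trans. C3 can be taken from lactic acid and can then control C2, first by 1,2-induction in a ketone reduction and then by a stereospecific substitution. The trans ring is also the more stable one.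

Three groups are fragile. The (E)-propenyl group does not tolerate hydrogenation, strong electrophiles or strong oxidants. The free ring-B phenol lies para to the benzylic C2–O1 bond, so strong acid (ionisation) or hot base (quinone methide) can open or epimerise C2. Both arenes are electron-rich.

The feature that opens the route is in ring A. C4a and C8a each carry oxygen and together stand at the oxidation level of an alkoxyacetyl unit, O4–C–C(=O). These are C3 and C2 of a 1,4-dioxan-2-one that already holds O4, both stereocentres and ring B. C5, C6, C7 (with its propenyl group) and C8 map onto a 3-methylhexa-2,4-dienoyl unit: the carbonyl carbon becomes C5 and the 3-methyl group becomes C8. Ring A can therefore be grown on the stereodefined heterocycle.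

## Retrosynthesis

**24 back to 22 (protecting group and O-methyl).** The ring-B phenol is masked as its methoxymethyl ether (23) and the C5 methyl ether is cut back to phenol 22. The acetal survives organomagnesium, hydride, lithium amides, Mitsunobu reagents and carbonate, and leaves under mild acid. A benzyl ether is excluded because hydrogenolysis would saturate the propenyl group and cleave C2–O1. Methylation is placed after ring closure because the closure itself tells the two ring-A oxygens apart.

**22 back to 21 (O1–C2).** Cutting the benzylic C–O bond gives resorcinol 21, whose two hydroxyls are equivalent, so no regiochemical question arises. The alternative cut at O4–C3 would need substitution at an unactivated secondary carbon. The forward step must invert a 1S benzylic carbinol to C2 (R), which an intramolecular Mitsunobu reaction does.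

**21 back to 13 and 18 (C4a–C5 and C8–C8a, the key cut).** Ring A is removed altogether. What remains is dioxanone 13, which contains both stereocentres, and the seven-carbon acid chloride 18. The neighbouring cut, an aryl ether synthesis at O4–C4a, would need a differentiated 5-propenylpyrogallol. The forward reaction needs C-acylation of the lactone enolate, deprotonation of one particular methyl group, and closure onto the lactone carbonyl. It forms no stereocentre, and ring A appears aromatic with the propenyl group in place.

**18 back to 14 and 15 (C2=C3 of the dienoyl unit).** Acid chloride 18 comes from acid 17 and ester 16. Ester 16 comes from (E)-pent-3-en-2-one 14 and phosphonate 15 by Horner–Wadsworth–Emmons olefination. The 4E alkene is bought. The olefination must place the ester trans to the propenyl group (2E), so that the 3-methyl group is cis to the carbonyl.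

**13 back to 9 (lactone carbonyl).** The lactone is taken from lactol 12, and the lactol from oxidative cleavage of the allyl ether in alcohol 9. An ester at this position was considered and rejected. It would have to survive the aryl Grignard reagent and then be lactonised without acid, which neither the acetal nor the electron-rich benzylic alcohol tolerates. The allyl group is inert to magnesium and hydride reagents and is unmasked under neutral conditions, at the cost of one extra step.

**9 back to 8 (C1–H).** The carbinol stereocentre is set by chelation-controlled reduction of α-alkoxy ketone 8. The lactate-derived centre directs hydride to give the 1S,2R (erythro) alcohol.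

**8 back to 4 and 6 (aryl–carbonyl bond).** Ketone 8 comes from Weinreb amide 4 and arylmagnesium bromide 7, made from bromide 6. The Weinreb amide prevents over-addition and keeps the α-centre away from base.

**4, 6 back to purchased materials.** Amide 4 is the allyl ether (allyl bromide 3) of hydroxy amide 2, made from methyl (R)-lactate 1. Bromide 6 is the methoxymethyl ether of 4-bromo-2,6-dimethoxyphenol 5.

## Roads not taken

**Alternative 1: carbene–epoxide dioxene annulation, aromatisation afterwards.**
- Cut: O4–C4a and O1–C2 together, with ring A carried as a cyclohexane-1,3-dione.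
- Forward key step: Rh2(OAc)4 converts methyl 4-diazo-3,5-dioxocyclohexane-1-carboxylate A2 into a carbene. The oxygen of 2,6-dimethoxy-4-[(2R,3R)-3-methyloxiran-2-yl]phenyl 2,2-dimethylpropanoate A3 attacks it. The benzylic C–O bond opens and the enolate oxygen closes on C2, giving the hexahydrobenzodioxinone ester A1.
- Merits: the heterocycle and both stereocentres come from one epoxide in one catalytic step. The O1/O4 regiochemistry is built in. The sequence before the key step is shorter than the seven steps needed for 13.
- Weak points: fidelity at C2 depends on how the benzylic bond breaks (tight ion pair or free cation). An aryl epoxide is prone to rearrange to a carbonyl compound under an electrophilic metal carbene. Diazodione carbenes are reluctant ylide formers and undergo Wolff rearrangement. After A1 the route still needs dehydrogenation to the phenol, O-methylation, conversion of the C7 ester to an (E)-propenyl group with geometric control, and deprotection.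
- Comparison: Alternative 1 is more convergent up to its key step. Against that, the chosen key step forms no stereocentre and delivers ring A at the right oxidation level with its side chain already in place.

**Alternative 2: iodoetherification of a branched allyl aryl ether.**
- Cut: O4–C3.
- Forward key step: in phenol A5, 3-{[(1S)-1-[3,5-dimethoxy-4-(methoxymethoxy)phenyl]prop-2-en-1-yl]oxy}-4-hydroxy-5-methoxybenzaldehyde, the vinyl group is activated by N-iodosuccinimide. The free phenol attacks the internal carbon in a 6-exo closure to give iodomethyl aldehyde A4.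
- Merits: ring A is purchased. Every step belongs to an established class. C2 comes from a catalytic asymmetric allylic etherification, for example [Ir(cod)Cl]2 with a chiral phosphoramidite.
- Weak points: the branched ether must be placed on the less acidic of two catechol oxygens, which costs protecting-group steps. C3 is set only by substrate control in the cyclisation, and 7-endo closure competes. The C–I bond must then be reduced beside an aldehyde, and the aldehyde olefinated with E selectivity.
- Comparison: the overall risk of Alternative 2 is arguably lower than that of the chosen key step. Against that, the chosen plan takes C3 from lactate with certainty, sets C2 by two well-understood events, and never has to make the (E)-propenyl double bond.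

**Alternative 3: benzodioxole to benzodioxane by oxonium ylide ring expansion.**
- Cut: O1–C2 and C2–C3.
- Forward key step: the aryl carbene from the salt of tosylhydrazone A8, on Rh2(PTTL)4 (dirhodium tetrakis[N-phthaloyl-tert-leucinate]; ligand enantiomer chosen for the 2R,3R product), adds to the less hindered acetal oxygen of 6-bromo-4-methoxy-2-methyl-1,3-benzodioxole A7. The acetal carbon then shifts to the carbene carbon, giving bromide A6.
- Merits: this is the shortest and most convergent route. One step makes a C–C bond, a C–O bond and both stereocentres from two simple fragments. The C7 bromide allows a late stereoretentive cross-coupling.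
- Weak points: a 1,2-shift of an oxonium ylide passes through a radical pair, so catalyst control over two new centres is doubtful. The acetal carbon of A7 is itself a stereocentre. Donor aryl carbenes dimerise and attack arenes. The two acetal oxygens are distinguished only by sterics.
- Comparison: if it worked, Alternative 3 would be clearly shorter. Against that, the chosen plan's stereochemistry comes from the chiral pool and from reliable reactions, and its one adventurous step forms no stereocentre.

Key step: step 11

## Route

Assumption: the two hydroxyl groups of 21 exchange by rotation about the aryl–oxygen bond and are chemically equivalent; 14 is used as the pure E isomer and only the 2E isomer of 16 is carried forward.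

Step 1
Reactants: 1 methyl (2R)-2-hydroxypropanoate (methyl (R)-lactate)
Product: 2 (2R)-2-hydroxy-N-methoxy-N-methylpropanamide
Conditions: MeNHOMe·HCl, i-PrMgCl, THF, −20 → 0 °C
Reagents that add atoms: N,O-dimethylhydroxylamine hydrochloride, CNOC.Cl
Why: Ester aminolysis by the chloromagnesium amide of N,O-dimethylhydroxylamine (Weinreb amide formation); the hydroxyl is carried as its magnesium alkoxide and the stereocentre is not enolised.

Step 2
Reactants: 2 (2R)-2-hydroxy-N-methoxy-N-methylpropanamide; 3 3-bromoprop-1-ene (allyl bromide)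
Product: 4 (2R)-N-methoxy-N-methyl-2-(prop-2-en-1-yloxy)propanamide
Conditions: NaH, Bu4NI (cat.), THF, 0 °C → rt
Reagents that add atoms: none
Why: Williamson etherification of the sodium alkoxide with a reactive allylic bromide; the α-proton of an amide is much less acidic than that of the ester, which is why the amide is made before the ether.

Step 3
Reactants: 5 4-bromo-2,6-dimethoxyphenol
Product: 6 5-bromo-1,3-dimethoxy-2-(methoxymethoxy)benzene
Conditions: NaH, MeOCH2Cl, THF, 0 °C → rt
Reagents that add atoms: chloromethyl methyl ether, COCCl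
Why: O-alkylation of the hindered phenoxide (MOM protection); the acetal is stable to magnesium, hydride, lithium amides, Mitsunobu reagents and carbonate.

Step 4
Reactants: 6 5-bromo-1,3-dimethoxy-2-(methoxymethoxy)benzene; 4 (2R)-N-methoxy-N-methyl-2-(prop-2-en-1-yloxy)propanamide
Product: 8 (2R)-1-[3,5-dimethoxy-4-(methoxymethoxy)phenyl]-2-(prop-2-en-1-yloxy)propan-1-one, via arylmagnesium bromide 7 (not isolated)
Conditions: Mg, I2 (cat.), THF, reflux; then 4, THF, −20 → 0 °C; aq. NH4Cl
Reagents that add atoms: none
Why: Magnesium insertion, then Grignard addition to the Weinreb amide; the chelated tetrahedral adduct holds until work-up, so the ketone forms once and its α-alkoxy stereocentre never meets base; the allyl ether is inert.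

Step 5
Reactants: 8 (2R)-1-[3,5-dimethoxy-4-(methoxymethoxy)phenyl]-2-(prop-2-en-1-yloxy)propan-1-one
Product: 9 (1S,2R)-1-[3,5-dimethoxy-4-(methoxymethoxy)phenyl]-2-(prop-2-en-1-yloxy)propan-1-ol
Conditions: Zn(BH4)2, Et2O, −30 → 0 °C
Reagents that add atoms: none
Why: Chelation-controlled (Cram chelate) reduction; zinc bridges the carbonyl and ether oxygens and hydride enters from the face bearing the C2 hydrogen, not the methyl group, which sets the carbinol as 1S (erythro).

Step 6
Reactants: 9 (1S,2R)-1-[3,5-dimethoxy-4-(methoxymethoxy)phenyl]-2-(prop-2-en-1-yloxy)propan-1-ol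
Product: 12 (5R,6S)-6-[3,5-dimethoxy-4-(methoxymethoxy)phenyl]-5-methyl-1,4-dioxan-2-ol (anomeric mixture), via triol 10 (not isolated), via hydroxy aldehyde 11 (not isolated)
Conditions: OsO4 (cat.), NaIO4, 2,6-lutidine, 1,4-dioxane/H2O, rt
Reagents that add atoms: osmium tetroxide, O=[Os](=O)(=O)=O (delivers the new oxygen); sodium periodate, [Na+].[O-][I](=O)(=O)=O (terminal oxidant that replenishes it)
Why: Lemieux–Johnson cleavage of the only alkene gives the alkoxyacetaldehyde, which the benzylic hydroxyl traps as a six-membered lactol; it is run before any propenyl group exists, and 2,6-lutidine keeps the medium from turning acidic.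

Step 7
Reactants: 12 (5R,6S)-6-[3,5-dimethoxy-4-(methoxymethoxy)phenyl]-5-methyl-1,4-dioxan-2-ol
Product: 13 (5R,6S)-6-[3,5-dimethoxy-4-(methoxymethoxy)phenyl]-5-methyl-1,4-dioxan-2-one
Conditions: TEMPO (cat.), PhI(OAc)2, CH2Cl2, rt
Reagents that add atoms: none
Why: Oxoammonium (TEMPO) oxidation of a lactol to the lactone, a standard neutral method that leaves the acetal and both stereocentres untouched.

Step 8
Reactants: 14 (3E)-pent-3-en-2-one; 15 triethyl phosphonoacetate
Product: 16 ethyl (2E,4E)-3-methylhexa-2,4-dienoate
Conditions: NaH, THF, 0 °C → rt; chromatography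
Reagents that add atoms: none
Why: Horner–Wadsworth–Emmons olefination of a methyl ketone; the ester should end mainly trans to the larger propenyl group (2E), the minor 2Z isomer is removed, and the 4E alkene is not affected.

Step 9
Reactants: 16 ethyl (2E,4E)-3-methylhexa-2,4-dienoate
Product: 17 (2E,4E)-3-methylhexa-2,4-dienoic acid
Conditions: LiOH, THF/MeOH/H2O, rt; then aq. HCl
Reagents that add atoms: lithium hydroxide, [Li+].[OH-]
Why: Saponification followed by acidification; the conjugated dienoate is stable to aqueous hydroxide at room temperature and the acid can be recrystallised to geometric purity.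

Step 10
Reactants: 17 (2E,4E)-3-methylhexa-2,4-dienoic acid
Product: 18 (2E,4E)-3-methylhexa-2,4-dienoyl chloride
Conditions: (COCl)2, DMF (cat.), CH2Cl2, 0 °C → rt; used crude
Reagents that add atoms: oxalyl chloride, O=C(Cl)C(=O)Cl
Why: Acid chloride formation through the chloroiminium species from oxalyl chloride and DMF; the by-products are gases, so no purification is needed.

Step 11
Reactants: 13 (5R,6S)-6-[3,5-dimethoxy-4-(methoxymethoxy)phenyl]-5-methyl-1,4-dioxan-2-one; 18 (2E,4E)-3-methylhexa-2,4-dienoyl chloride
Product: 21 2-{[(1S,2R)-1-[3,5-dimethoxy-4-(methoxymethoxy)phenyl]-1-hydroxypropan-2-yl]oxy}-5-[(1E)-prop-1-en-1-yl]benzene-1,3-diol, via beta-keto lactone 19 (not isolated), via cyclohexenedione 20 (not isolated)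
Conditions: LiN(SiMe3)2 (2.1 equiv), THF, −78 °C; 18 (1.05 equiv), −78 °C; then LiN(i-Pr)2 (3 equiv), −78 → 0 °C; AcOH, aq. NH4Cl
Reagents that add atoms: none
Why: LiN(SiMe3)2 converts 13 into its lithium enolate, which 18 acylates at carbon (Claisen-type acylation, C4a–C5), and the second equivalent of base takes the acidic proton of beta-keto lactone 19 so that all of 13 is consumed. LiN(i-Pr)2 then removes a proton from the 3-methyl group of the dienoyl unit, which the 2E geometry holds next to the lithium-bearing oxygen, and the carbanion adds to the lactone carbonyl in a 6-exo-trig closure (C8–C8a, a vinylogous Dieckmann condensation). Collapse of the tetrahedral intermediate expels the benzylic alkoxide, which stays attached through the ether, and cyclohexenedione 20 loses a proton to give the resorcinol dianion; this aromatisation makes the sequence irreversible. The closest known reaction type is the polyketide-style anionic benzannulation of ester enolates (acylation by a 3-methylalk-2-enoyl donor, γ-deprotonation, Dieckmann closure, tautomerisation to a resorcinol); here the ester is a lactone, so the leaving alkoxide remains in the molecule. The step needs carbon over oxygen acylation, favoured by a lithium enolate in THF at −78 °C, and deprotonation at the 3-methyl group instead of the propenyl methyl, favoured by proximity to the oxygen-bound lithium and secured because only this carbanion can reach the lactone carbon through a six-membered transition state. Lithium held between the enolate oxygen and ring oxygen O4 places the dienyl chain on the side of the lactone carbonyl, which is the geometry the closure requires. No stereocentre is formed, and the two existing ones carry no acidic hydrogen. If 18 loses HCl to a vinylketene, addition of the enolate to that ketene gives the same dienolate, so this side path feeds the same product.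

Step 12
Reactants: 21 2-{[(1S,2R)-1-[3,5-dimethoxy-4-(methoxymethoxy)phenyl]-1-hydroxypropan-2-yl]oxy}-5-[(1E)-prop-1-en-1-yl]benzene-1,3-diol
Product: 22 (2R,3R)-2-[3,5-dimethoxy-4-(methoxymethoxy)phenyl]-3-methyl-7-[(1E)-prop-1-en-1-yl]-2,3-dihydro-1,4-benzodioxin-5-ol
Conditions: PPh3, DIAD, THF (0.01 M), 0 °C → rt
Reagents that add atoms: none
Why: Intramolecular Mitsunobu etherification; either of the two equivalent phenols displaces the activated benzylic oxygen in a 6-exo-tet SN2 closure with inversion, turning the 1S carbinol into C2 (R), trans to the C3 methyl group; dilution suppresses intermolecular etherification and the trans ring is also the more stable one.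

Step 13
Reactants: 22 (2R,3R)-2-[3,5-dimethoxy-4-(methoxymethoxy)phenyl]-3-methyl-7-[(1E)-prop-1-en-1-yl]-2,3-dihydro-1,4-benzodioxin-5-ol
Product: 23 (2R,3R)-2-[3,5-dimethoxy-4-(methoxymethoxy)phenyl]-5-methoxy-3-methyl-7-[(1E)-prop-1-en-1-yl]-2,3-dihydro-1,4-benzodioxine
Conditions: MeI, K2CO3, acetone, 50 °C
Reagents that add atoms: iodomethane, CI
Why: Williamson methylation of the single remaining phenol; no other acidic hydroxyl is present.

Step 14
Reactants: 23 (2R,3R)-2-[3,5-dimethoxy-4-(methoxymethoxy)phenyl]-5-methoxy-3-methyl-7-[(1E)-prop-1-en-1-yl]-2,3-dihydro-1,4-benzodioxine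
Product: 24 2,6-dimethoxy-4-{(2R,3R)-5-methoxy-3-methyl-7-[(1E)-prop-1-en-1-yl]-2,3-dihydro-1,4-benzodioxin-2-yl}phenol
Conditions: HCl (cat.), MeOH/THF, 40 °C
Reagents that add atoms: none
Why: Acid-catalysed transacetalisation of the aryl MOM ether to methanol; an aryl acetal flanked by two methoxy groups should cleave under acid mild enough to spare the benzylic ether and the propenyl group.

## Compound list

1 | methyl (2R)-2-hydroxypropanoate | COC(=O)[C@@H](C)O | starting material
2 | (2R)-2-hydroxy-N-methoxy-N-methylpropanamide | CON(C)C(=O)[C@@H](C)O | intermediate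
3 | 3-bromoprop-1-ene | C=CCBr | starting material
4 | (2R)-N-methoxy-N-methyl-2-(prop-2-en-1-yloxy)propanamide | CON(C)C(=O)[C@@H](C)OCC=C | intermediate
5 | 4-bromo-2,6-dimethoxyphenol | COc1cc(Br)cc(OC)c1O | starting material
6 | 5-bromo-1,3-dimethoxy-2-(methoxymethoxy)benzene | COCOc1c(OC)cc(Br)cc1OC | intermediate
7 | [3,5-dimethoxy-4-(methoxymethoxy)phenyl]magnesium bromide | COCOc1c(OC)cc([Mg]Br)cc1OC | intermediate
8 | (2R)-1-[3,5-dimethoxy-4-(methoxymethoxy)phenyl]-2-(prop-2-en-1-yloxy)propan-1-one | C=CCO[C@H](C)C(=O)c1cc(OC)c(OCOC)c(OC)c1 | intermediate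
9 | (1S,2R)-1-[3,5-dimethoxy-4-(methoxymethoxy)phenyl]-2-(prop-2-en-1-yloxy)propan-1-ol | C=CCO[C@H](C)[C@@H](O)c1cc(OC)c(OCOC)c(OC)c1 | intermediate
10 | 3-{[(1S,2R)-1-[3,5-dimethoxy-4-(methoxymethoxy)phenyl]-1-hydroxypropan-2-yl]oxy}propane-1,2-diol (both epimers at the new carbinol) | OCC(O)CO[C@H](C)[C@@H](O)c1cc(OC)c(OCOC)c(OC)c1 | intermediate
11 | 2-{[(1S,2R)-1-[3,5-dimethoxy-4-(methoxymethoxy)phenyl]-1-hydroxypropan-2-yl]oxy}acetaldehyde | O=CCO[C@H](C)[C@@H](O)c1cc(OC)c(OCOC)c(OC)c1 | intermediate
12 | (5R,6S)-6-[3,5-dimethoxy-4-(methoxymethoxy)phenyl]-5-methyl-1,4-dioxan-2-ol (anomeric mixture) | OC1CO[C@H](C)[C@H](c2cc(OC)c(OCOC)c(OC)c2)O1 | intermediate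
13 | (5R,6S)-6-[3,5-dimethoxy-4-(methoxymethoxy)phenyl]-5-methyl-1,4-dioxan-2-one | O=C1CO[C@H](C)[C@H](c2cc(OC)c(OCOC)c(OC)c2)O1 | intermediate
14 | (3E)-pent-3-en-2-one | C/C=C/C(C)=O | starting material
15 | triethyl phosphonoacetate | CCOC(=O)CP(=O)(OCC)OCC | starting material
16 | ethyl (2E,4E)-3-methylhexa-2,4-dienoate | C/C=C/C(C)=C/C(=O)OCC | intermediate
17 | (2E,4E)-3-methylhexa-2,4-dienoic acid | C/C=C/C(C)=C/C(=O)O | intermediate
18 | (2E,4E)-3-methylhexa-2,4-dienoyl chloride | C/C=C/C(C)=C/C(=O)Cl | intermediate
19 | (5R,6S)-6-[3,5-dimethoxy-4-(methoxymethoxy)phenyl]-5-methyl-3-[(2E,4E)-3-methylhexa-2,4-dienoyl]-1,4-dioxan-2-one (C3 unassigned; lithium enolate in the flask) | C/C=C/C(C)=C/C(=O)C1O[C@H](C)[C@H](c2cc(OC)c(OCOC)c(OC)c2)OC1=O | intermediate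
20 | 2-{[(1S,2R)-1-[3,5-dimethoxy-4-(methoxymethoxy)phenyl]-1-hydroxypropan-2-yl]oxy}-5-[(1E)-prop-1-en-1-yl]cyclohex-4-ene-1,3-dione (lithium salt in the flask) | C/C=C/C1=CC(=O)C(O[C@H](C)[C@@H](O)c2cc(OC)c(OCOC)c(OC)c2)C(=O)C1 | intermediate
21 | 2-{[(1S,2R)-1-[3,5-dimethoxy-4-(methoxymethoxy)phenyl]-1-hydroxypropan-2-yl]oxy}-5-[(1E)-prop-1-en-1-yl]benzene-1,3-diol | C/C=C/c1cc(O)c(O[C@H](C)[C@@H](O)c2cc(OC)c(OCOC)c(OC)c2)c(O)c1 | intermediate
22 | (2R,3R)-2-[3,5-dimethoxy-4-(methoxymethoxy)phenyl]-3-methyl-7-[(1E)-prop-1-en-1-yl]-2,3-dihydro-1,4-benzodioxin-5-ol | C/C=C/c1cc(O)c2c(c1)O[C@H](c1cc(OC)c(OCOC)c(OC)c1)[C@@H](C)O2 | intermediate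
23 | (2R,3R)-2-[3,5-dimethoxy-4-(methoxymethoxy)phenyl]-5-methoxy-3-methyl-7-[(1E)-prop-1-en-1-yl]-2,3-dihydro-1,4-benzodioxine | C/C=C/c1cc(OC)c2c(c1)O[C@H](c1cc(OC)c(OCOC)c(OC)c1)[C@@H](C)O2 | intermediate
24 | 2,6-dimethoxy-4-{(2R,3R)-5-methoxy-3-methyl-7-[(1E)-prop-1-en-1-yl]-2,3-dihydro-1,4-benzodioxin-2-yl}phenol | C/C=C/c1cc(OC)c2c(c1)O[C@H](c1cc(OC)c(O)c(OC)c1)[C@@H](C)O2 | target

## Step count and least certain steps

Total: 14 steps. Longest linear sequence: 10 steps (steps 1, 2, 4, 5, 6, 7, 11, 12, 13, 14).

**Step 11 (key step).** Three processes could defeat it: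
- acylation of the enolate at oxygen, or consumption of the acid chloride by the amide base, before the C4a–C5 bond forms;
- proton removal from the propenyl methyl instead of the 3-methyl group, which scrambles the diene geometry on reprotonation;
- failure of the dianion to add to a lactone carbonyl that is itself part of the enolate, so that the intermediate decomposes on warming.

Fallback: ring A is bought instead of built. This path sets out from arylmagnesium bromide 7 and comes back to the route at 23.
- Commercial 3,4-dihydroxy-5-methoxybenzaldehyde is etherified at its more acidic 4-hydroxyl (para to the formyl group) with methyl (S)-lactate under Mitsunobu conditions (PPh3, DIAD, THF; inversion). This gives methyl (2R)-2-(4-formyl-2-hydroxy-6-methoxyphenoxy)propanoate F1.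
- The remaining phenol is silylated at once (t-BuMe2SiCl, imidazole, DMF) to methyl (2R)-2-{2-[(tert-butyldimethylsilyl)oxy]-4-formyl-6-methoxyphenoxy}propanoate F2.
- Takai olefination (CrCl2, CH3CHI2, THF) converts the formyl group into the (E)-propenyl group of methyl (2R)-2-{2-[(tert-butyldimethylsilyl)oxy]-6-methoxy-4-[(1E)-prop-1-en-1-yl]phenoxy}propanoate F3.
- MeNHOMe·HCl and i-PrMgCl give (2R)-2-{2-[(tert-butyldimethylsilyl)oxy]-6-methoxy-4-[(1E)-prop-1-en-1-yl]phenoxy}-N-methoxy-N-methylpropanamide F4.
- Addition of 7 gives (2R)-2-{2-[(tert-butyldimethylsilyl)oxy]-6-methoxy-4-[(1E)-prop-1-en-1-yl]phenoxy}-1-[3,5-dimethoxy-4-(methoxymethoxy)phenyl]propan-1-one F5.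
- Zn(BH4)2 reduces it under chelation control to (1S,2R)-2-{2-[(tert-butyldimethylsilyl)oxy]-6-methoxy-4-[(1E)-prop-1-en-1-yl]phenoxy}-1-[3,5-dimethoxy-4-(methoxymethoxy)phenyl]propan-1-ol F6.
- Bu4NF frees 2-{[(1S,2R)-1-[3,5-dimethoxy-4-(methoxymethoxy)phenyl]-1-hydroxypropan-2-yl]oxy}-3-methoxy-5-[(1E)-prop-1-en-1-yl]phenol F7.
- Mitsunobu closure as in step 12 then gives 23.

Every operation is a standard one for aryl ethers of this kind. The price is that the benzannulation is given up.

**Step 12.** The activated benzylic alcohol carries a para oxygen substituent and may ionise before displacement. Loss of clean inversion would give some C2 epimer, and intermolecular etherification may compete.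

Fallback: thermodynamic control at C2 in place of kinetic inversion. This path sets out from 21 and comes back at 24.
- The epimer mixture from the ring closure is carried through steps 13 and 14 without separation.
- The cis series is (2S,3R)-2-[3,5-dimethoxy-4-(methoxymethoxy)phenyl]-3-methyl-7-[(1E)-prop-1-en-1-yl]-2,3-dihydro-1,4-benzodioxin-5-ol F8, its methyl ether (2S,3R)-2-[3,5-dimethoxy-4-(methoxymethoxy)phenyl]-5-methoxy-3-methyl-7-[(1E)-prop-1-en-1-yl]-2,3-dihydro-1,4-benzodioxine F9, and the free phenol 2,6-dimethoxy-4-{(2S,3R)-5-methoxy-3-methyl-7-[(1E)-prop-1-en-1-yl]-2,3-dihydro-1,4-benzodioxin-2-yl}phenol F10.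
- F10 is equilibrated with 24 by K2CO3 in DMF at 60 °C. The ring-B phenoxide opens C2–O1 reversibly to a para-quinone methide, and reclosure should favour the trans ring.

**Step 5.** The aryl ketone oxygen is a weak donor, so chelation may be incomplete and the facial selectivity poor.

Fallback: reagent control in place of substrate control. It sets out from 8 and comes back at 9, and makes no new compound. Ketone 8 is reduced with BH3·SMe2 and the B-methyl oxazaborolidine derived from (S)-diphenylprolinol (CBS reduction). With the aryl group as the large substituent this should deliver hydride to the face that gives the 1S carbinol.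

**Step 7.** The oxoammonium salt may oxidise the benzylic carbinol of the open-chain tautomer in competition with the lactol C–H.

Fallback: oxidise the aldehyde tautomer selectively and close the ring by dehydration. It sets out from 12 and comes back at 13.
- Pinnick oxidation (NaClO2, NaH2PO4, 2-methylbut-2-ene, t-BuOH/H2O) gives 2-{[(1S,2R)-1-[3,5-dimethoxy-4-(methoxymethoxy)phenyl]-1-hydroxypropan-2-yl]oxy}acetic acid F11.
- A carbodiimide (N-(3-dimethylaminopropyl)-N′-ethylcarbodiimide hydrochloride, 4-dimethylaminopyridine cat., CH2Cl2) lactonises F11 to 13.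

## Further compounds

F1 | step 11 | methyl (2R)-2-(4-formyl-2-hydroxy-6-methoxyphenoxy)propanoate | COC(=O)[C@@H](C)Oc1c(O)cc(C=O)cc1OC
F2 | step 11 | methyl (2R)-2-{2-[(tert-butyldimethylsilyl)oxy]-4-formyl-6-methoxyphenoxy}propanoate | COC(=O)[C@@H](C)Oc1c(O[Si](C)(C)C(C)(C)C)cc(C=O)cc1OC
F3 | step 11 | methyl (2R)-2-{2-[(tert-butyldimethylsilyl)oxy]-6-methoxy-4-[(1E)-prop-1-en-1-yl]phenoxy}propanoate | COC(=O)[C@@H](C)Oc1c(O[Si](C)(C)C(C)(C)C)cc(/C=C/C)cc1OC
F4 | step 11 | (2R)-2-{2-[(tert-butyldimethylsilyl)oxy]-6-methoxy-4-[(1E)-prop-1-en-1-yl]phenoxy}-N-methoxy-N-methylpropanamide | CON(C)C(=O)[C@@H](C)Oc1c(O[Si](C)(C)C(C)(C)C)cc(/C=C/C)cc1OC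
F5 | step 11 | (2R)-2-{2-[(tert-butyldimethylsilyl)oxy]-6-methoxy-4-[(1E)-prop-1-en-1-yl]phenoxy}-1-[3,5-dimethoxy-4-(methoxymethoxy)phenyl]propan-1-one | C/C=C/c1cc(OC)c(O[C@H](C)C(=O)c2cc(OC)c(OCOC)c(OC)c2)c(O[Si](C)(C)C(C)(C)C)c1
F6 | step 11 | (1S,2R)-2-{2-[(tert-butyldimethylsilyl)oxy]-6-methoxy-4-[(1E)-prop-1-en-1-yl]phenoxy}-1-[3,5-dimethoxy-4-(methoxymethoxy)phenyl]propan-1-ol | C/C=C/c1cc(OC)c(O[C@H](C)[C@@H](O)c2cc(OC)c(OCOC)c(OC)c2)c(O[Si](C)(C)C(C)(C)C)c1
F7 | step 11 | 2-{[(1S,2R)-1-[3,5-dimethoxy-4-(methoxymethoxy)phenyl]-1-hydroxypropan-2-yl]oxy}-3-methoxy-5-[(1E)-prop-1-en-1-yl]phenol | C/C=C/c1cc(OC)c(O[C@H](C)[C@@H](O)c2cc(OC)c(OCOC)c(OC)c2)c(O)c1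
F8 | step 12 | (2S,3R)-2-[3,5-dimethoxy-4-(methoxymethoxy)phenyl]-3-methyl-7-[(1E)-prop-1-en-1-yl]-2,3-dihydro-1,4-benzodioxin-5-ol | C/C=C/c1cc(O)c2c(c1)O[C@@H](c1cc(OC)c(OCOC)c(OC)c1)[C@@H](C)O2
F9 | step 12 | (2S,3R)-2-[3,5-dimethoxy-4-(methoxymethoxy)phenyl]-5-methoxy-3-methyl-7-[(1E)-prop-1-en-1-yl]-2,3-dihydro-1,4-benzodioxine | C/C=C/c1cc(OC)c2c(c1)O[C@@H](c1cc(OC)c(OCOC)c(OC)c1)[C@@H](C)O2
F10 | step 12 | 2,6-dimethoxy-4-{(2S,3R)-5-methoxy-3-methyl-7-[(1E)-prop-1-en-1-yl]-2,3-dihydro-1,4-benzodioxin-2-yl}phenol | C/C=C/c1cc(OC)c2c(c1)O[C@@H](c1cc(OC)c(O)c(OC)c1)[C@@H](C)O2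
F0 | step 5 | none | none
F11 | step 7 | 2-{[(1S,2R)-1-[3,5-dimethoxy-4-(methoxymethoxy)phenyl]-1-hydroxypropan-2-yl]oxy}acetic acid | OC(=O)CO[C@H](C)[C@@H](O)c1cc(OC)c(OCOC)c(OC)c1
A1 | alternative 1 | methyl (2R,3R)-2-[4-(2,2-dimethylpropanoyloxy)-3,5-dimethoxyphenyl]-3-methyl-5-oxo-2,3,5,6,7,8-hexahydro-1,4-benzodioxine-7-carboxylate (C7 epimers) | COC(=O)C1CC(=O)C2=C(C1)O[C@H](c1cc(OC)c(OC(=O)C(C)(C)C)c(OC)c1)[C@@H](C)O2
A2 | alternative 1 | methyl 4-diazo-3,5-dioxocyclohexane-1-carboxylate | COC(=O)C1CC(=O)C(=[N+]=[N-])C(=O)C1
A3 | alternative 1 | 2,6-dimethoxy-4-[(2R,3R)-3-methyloxiran-2-yl]phenyl 2,2-dimethylpropanoate | C[C@H]1O[C@@H]1c1cc(OC)c(OC(=O)C(C)(C)C)c(OC)c1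
A4 | alternative 2 | (2R,3S)-2-[3,5-dimethoxy-4-(methoxymethoxy)phenyl]-3-(iodomethyl)-5-methoxy-2,3-dihydro-1,4-benzodioxine-7-carbaldehyde | O=Cc1cc(OC)c2c(c1)O[C@H](c1cc(OC)c(OCOC)c(OC)c1)[C@@H](CI)O2
A5 | alternative 2 | 3-{[(1S)-1-[3,5-dimethoxy-4-(methoxymethoxy)phenyl]prop-2-en-1-yl]oxy}-4-hydroxy-5-methoxybenzaldehyde | O=Cc1cc(OC)c(O)c(c1)O[C@H](c1cc(OC)c(OCOC)c(OC)c1)C=C
A6 | alternative 3 | 4-[(2R,3R)-7-bromo-5-methoxy-3-methyl-2,3-dihydro-1,4-benzodioxin-2-yl]-2,6-dimethoxyphenyl 2,2-dimethylpropanoate | Brc1cc(OC)c2c(c1)O[C@H](c1cc(OC)c(OC(=O)C(C)(C)C)c(OC)c1)[C@@H](C)O2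
A7 | alternative 3 | 6-bromo-4-methoxy-2-methyl-1,3-benzodioxole (racemic) | CC1Oc2cc(Br)cc(OC)c2O1
A8 | alternative 3 | 2,6-dimethoxy-4-[(E)-{2-[(4-methylphenyl)sulfonyl]hydrazinylidene}methyl]phenyl 2,2-dimethylpropanoate | Cc1ccc(cc1)S(=O)(=O)N/N=C/c1cc(OC)c(OC(=O)C(C)(C)C)c(OC)c1
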